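The data are calculated for substances that don't exist.

- I cannot read an order in free catalyst or in reagent from the elm run, since that flask has a single charge of each, so I must decide by reckoning which charge my next run changes.

- elm: substrate 0.40 M; reagent 1.6 M; free catalyst 1.2 mM; impurity 0.65 mM; the very flask that is asked about, followed so far
- flask: substrate 0.40 M; reagent 1.60 M; free catalyst 1.2 mM; impurity 0.65 mM

elm run (percent of the substrate charged)

| time / h | target / % | substrate / % |
|---|---|---|
| 0.667 | 1.2 | 98.9 |
| 2.00 | 2.3 | 96.5 |
| 4.00 | 5.2 | 95.2 |
| 6.00 | 7.3 | 92.9 |
| 8.00 | 9.1 | 91.0 |

(standard deviation of a reading: 0.3 percentage points)

- steps under discussion: catalyst intermediate D -> free catalyst + target; reagent + free catalyst <-> catalyst intermediate A; substrate + catalyst intermediate A -> catalyst intermediate B; catalyst intermediate C -> by-product + catalyst intermediate D; free catalyst + impurity -> spent catalyst; catalyst intermediate B -> catalyst intermediate C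
- no earlier run changes the charge of free catalyst; that part of a forecast is a guess
- no earlier run changes the charge of reagent; that part of a forecast is a guess

* apparent order in free catalyst when 10 % of the substrate are converted (percent change of the rate of making target for one percent more free catalyst charged)
* apparent order in reagent when 10 % of the substrate are converted (percent change of the rate of making target for one percent more reagent charged)

- In the elm run, target reads 5.2 % after 4.00 h and 9.1 % after 8.00 h: a factor 1.75 for twice the time, so that line bends little, and substrate at 91.0 % puts the asked moment just past the last reading.
- In this flask, impurity turns free catalyst into spent catalyst one for one, and its charge is 54.2 % of the catalyst charge, smaller, so a fraction 0.458 of the charge can survive.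
- I freeze the working catalyst at that surviving fraction. The poison takes a fixed amount, so each extra percent of charge lands on the survivors.
- My poison lever, the charge of catalyst over the charge minus the impurity, 2.18, is then, if the rate follows the survivors, the percent change of rate per percent more catalyst charged.
- I have no such reckoning for reagent; my next run raises the catalyst charge and leaves reagent and impurity as they are, because that lever exceeds plain proportion.
- The forecast gives 2.1 in free catalyst and 0.4 in reagent, the second with the words “The order in reagent is undetermined because reagent was never varied”.
- This flask gives 2.0 and 0.45, the first a little under my lever.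

    catalyst intermediate D → free catalyst + target (k = 31.0 h⁻¹)
    reagent + free catalyst ⇌ catalyst intermediate A (K = 2.00 L mol⁻¹, k = 36.0 L mol⁻¹ h⁻¹)
    substrate + catalyst intermediate A → catalyst intermediate B (k = 39.0 L mol⁻¹ h⁻¹)
    catalyst intermediate C → by-product + catalyst intermediate D (k = 220 h⁻¹)
    free catalyst + impurity → spent catalyst (k = 1700 L mol⁻¹ h⁻¹)
    catalyst intermediate B → catalyst intermediate C (k = 38.0 h⁻¹)

- Near the asked moment, at 0.400 d, the poison step is still running alongside the round in this flask, with 6.22 % of the impurity left and spent catalyst at 50.8 % of the catalyst charged; by 2.00 d impurity reads 0 % and spent catalyst 54.2 %. The round runs on in this flask with catalyst intermediate A, its resting state, the largest working form at 24.7 % of the catalyst charged, and target stands at 62.8 % after 4.00 d.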